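## Retrosynthetic overview
1. Methyl diacarnoate A (18) comes from the vinyl-dioxane 16 by oxidative cleavage of the vinyl group to the acid 17, then methylation. The vinyl group is a masked CO2Me.
2. The quaternary peroxide carbon C6 (Me and CH2CH2Ar) is set by the proposed new step: axial methylation of the cyclic peroxycarbenium ion derived from the 3-methoxy-1,2-dioxane 15.
3. The 1,2-dioxane ring is closed by hydroperoxy-ketal transketalization of 14. The hydroperoxide comes from SN2 displacement (inversion) of the anti mesylate 13 by HOO⁻.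
4. The anti Me/O stereodiad comes from Brown (E)-crotylboration of the ketal aldehyde 10.
5. The enone ring is made first, by Stork–Danheiser transposition (steps 1–3). The dioxane ring is formed at step 11.

## Assumptions
- 4,4-Dimethylcyclohexane-1,3-dione (1), 2-(2-bromoethyl)-1,3-dioxolane (precursor of Grignard 4), 4-bromobut-1-ene (precursor of Grignard 6) and trans-2-butene are commercial.
- I assume the Ipc2B antipode from (−)-Ipc2BOMe (made from (+)-α-pinene) gives the (3S,4R) alcohol. If Mosher analysis shows the other alcohol, switch to (+)-Ipc2BOMe.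

## Route

**Step 1**
Reactants: 1, 4,4-dimethylcyclohexane-1,3-dione
Product: 2, 2,4,4-trimethylcyclohexane-1,3-dione
Conditions: MeI, 1 M aq. NaOH, 50 °C
Reagents that add atoms: methyl iodide, CI
Why: C-Alkylation of the doubly activated C2 of the cyclic 1,3-dione enolate in water (known 2-methylation of cyclic 1,3-diones).

**Step 2**
Reactants: 2
Product: 3, 3-isobutoxy-2,6,6-trimethylcyclohex-2-en-1-one
Conditions: iBuOH, cat. TsOH·H2O, PhH, reflux, Dean–Stark
Reagents that add atoms: isobutanol, CC(C)CO
Why: Vinylogous-ester formation occurs at the carbonyl remote from the CMe2 group. The hindered carbonyl next to CMe2 stays as the ketone that is attacked in step 3.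

**Step 3**
Reactants: 3; 4, 2-(1,3-dioxolan-2-yl)ethylmagnesium bromide
Product: 5, 3-(2,6,6-trimethyl-3-oxocyclohex-1-en-1-yl)propanal
Conditions: 4 (2 equiv), CeCl3, THF, 0 °C→rt; then 3 M aq. HCl, THF, 50 °C
Reagents that add atoms: 4, Br[Mg]CCC1OCCO1 (its carbon chain is retained, and the dioxolane becomes CHO); water, O (hydrolysis)
Why: Stork–Danheiser 1,2-addition of the Grignard to the ketone C=O next to CMe2 (CeCl3 activated). Acid hydrolysis of the enol ether with allylic transposition gives the 3-alkyl-2,4,4-trimethylcyclohexenone, with the chain on the carbon next to CMe2 as in the target. The same acid cleaves the dioxolane to the aldehyde.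

**Step 4**
Reactants: 5; 6, 3-butenylmagnesium bromide
Product: 7, 3-(3-hydroxyhept-6-en-1-yl)-2,4,4-trimethylcyclohex-2-en-1-one (racemic; the stereocentre is destroyed in step 5)
Conditions: 6 (1.05 equiv), THF, −78 °C
Reagents that add atoms: 6, C=CCC[Mg]Br
Why: Grignard addition. The aldehyde is far more reactive than the hindered, conjugated tetrasubstituted enone at −78 °C.

**Step 5**
Reactants: 7
Product: 8, 3-(3-oxohept-6-en-1-yl)-2,4,4-trimethylcyclohex-2-en-1-one
Conditions: Dess–Martin periodinane, NaHCO3, CH2Cl2, rt
Reagents that add atoms: none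
Why: Mild oxidation of the secondary alcohol to the ketone. The terminal alkene and the enone are untouched.

**Step 6**
Reactants: 8
Product: 9, 3-(3,3-dimethoxyhept-6-en-1-yl)-2,4,4-trimethylcyclohex-2-en-1-one
Conditions: HC(OMe)3, MeOH, cat. TsOH, rt; Et3N quench
Reagents that add atoms: methanol, CO; trimethyl orthoformate, COC(OC)OC (together they supply the two OMe groups)
Why: Ketalization of the unhindered aliphatic ketone. The hindered, tetrasubstituted enone C=O does not ketalize.

**Step 7**
Reactants: 9
Product: 10, 4,4-dimethoxy-6-(2,6,6-trimethyl-3-oxocyclohex-1-en-1-yl)hexanal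
Conditions: OsO4 (2 mol%), NaIO4, 2,6-lutidine, dioxane/H2O, rt
Reagents that add atoms: sodium periodate, [Na+].[O-]I(=O)(=O)=O (source of the aldehyde O); water, O
Why: Lemieux–Johnson cleavage. OsO4 attacks the unhindered terminal alkene and not the tetrasubstituted enone, and lutidine buffers the medium so the ketal survives.

**Step 8**
Reactants: 10; 11, (E)-crotyl-B(Ipc)2 (prepared in situ)
Product: 12, (3S,4R)-7,7-dimethoxy-3-methyl-9-(2,6,6-trimethyl-3-oxocyclohex-1-en-1-yl)non-1-en-4-ol (anti)
Conditions: 11 from trans-2-butene, n-BuLi, KOtBu, THF, −45 °C; then (−)-Ipc2BOMe, −78 °C; then BF3·OEt2; add 10, −78 °C, 3 h; then NaOH, H2O2, 0 °C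
Reagents that add atoms: 11, C/C=C/CB(C1C(C)C2CC(C1)C2(C)C)C1C(C)C2CC(C1)C2(C)C (connectivity only; it delivers the C4H7 crotyl unit)
Why: Brown crotylboration through a chair Zimmerman–Traxler transition state. The E-crotyl geometry gives the anti relationship and the Ipc ligands set the absolute face. C3 (S) becomes the ester α-carbon, and C4 (R) is inverted in step 10 to become ring C3 of the target.

**Step 9**
Reactants: 12
Product: 13, O-mesylate of 12 (configuration retained)
Conditions: MsCl, Et3N, CH2Cl2, 0 °C
Reagents that add atoms: methanesulfonyl chloride, CS(=O)(=O)Cl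
Why: Standard sulfonylation of the secondary alcohol; no stereocentre is touched.

**Step 10**
Reactants: 13
Product: 14, (3S,4S)-4-hydroperoxy-7,7-dimethoxy-3-methyl-9-(2,6,6-trimethyl-3-oxocyclohex-1-en-1-yl)non-1-ene
Conditions: 50% aq. H2O2 (20 equiv), KOH, THF/MeOH, 0 °C→rt
Reagents that add atoms: hydrogen peroxide, OO
Why: SN2 displacement of the secondary mesylate by HOO⁻ with Walden inversion converts the anti mesylate into the syn-related peroxide required in the target. The ketal is base-stable, and the hindered β,β-disubstituted enone is a poor Weitz–Scheffer substrate.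

**Step 11**
Reactants: 14
Product: 15, (3S)-3-[(2S)-but-3-en-2-yl]-6-methoxy-6-[2-(2,6,6-trimethyl-3-oxocyclohex-1-en-1-yl)ethyl]-1,2-dioxane (mixture at C6)
Conditions: PPTS (0.2 equiv), CH2Cl2, 4 Å MS, rt
Reagents that add atoms: none (MeOH is lost)
Why: Acid-catalysed intramolecular transketalization of the hydroperoxide onto the dimethyl ketal closes the six-membered peroxide ring. The C6 anomeric mixture is harmless because step 12 converges both anomers through one cation.

**Step 12**
Reactants: 15
Product: 16, (3S,6R)-3-[(2S)-but-3-en-2-yl]-6-methyl-6-[2-(2,6,6-trimethyl-3-oxocyclohex-1-en-1-yl)ethyl]-1,2-dioxane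
Conditions: AlMe3 (3 equiv), CH2Cl2, −78 °C→−30 °C
Reagents that add atoms: trimethylaluminum, C[Al](C)C (delivers the methyl group)
Why: Proposed new method: Lewis-acid ionization of the OMe group of the cyclic peroxyketal 15 gives a 1,2-dioxan-3-ylium (peroxycarbenium) ion with the C3 side chain equatorial, and AlMe3 delivers methyl axially through a chair-like transition state, creating the tetrasubstituted peroxide carbon C6 with Me cis to the C3 side chain and the arylethyl chain equatorial (the target diastereomer). Both C6 anomers of 15 ionize to the same cation, so the anomer mixture is irrelevant. The closest known reactions are Lewis-acid C-glycosylation of cyclic acetals with Me3Al and Lewis-acid allylation of peroxyacetals; the new feature is a methyl nucleophile on a peroxyketal to make a quaternary peroxide stereocentre.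

**Step 13**
Reactants: 16
Product: 17, (2R)-2-{(3S,6R)-6-methyl-6-[2-(2,6,6-trimethyl-3-oxocyclohex-1-en-1-yl)ethyl]-1,2-dioxan-3-yl}propanoic acid (the free acid of the target)
Conditions: OsO4 (5 mol%), Oxone, DMF, rt
Reagents that add atoms: Oxone (KHSO5), [K+].OOS(=O)(=O)[O-] (source of the carboxyl oxygens)
Why: OsO4/Oxone oxidative cleavage takes the terminal alkene directly to the carboxylic acid. The transient α-branched aldehyde has little time to epimerize, and the dialkyl peroxide and the tetrasubstituted enone survive.

**Step 14**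
Reactants: 17
Product: 18, methyl diacarnoate A (target)
Conditions: TMSCHN2, MeOH/PhMe, 0 °C
Reagents that add atoms: trimethylsilyldiazomethane, C[Si](C)(C)[CH-][N+]#N (delivers CH3); methanol, CO
Why: Neutral esterification, so there is no epimerization at the α-carbon and no β-elimination of the peroxide.

## Stereochemical check
Target: ester α-carbon R, ring C3 S, ring C6 R, with the C3 side chain and the C6 methyl cis on the dioxane. The alcohol 12 is (3S,4R) and anti. Inversion at C4 in step 10 gives the syn-related 14, whose SMILES matches the target fragment. Step 12 sets C6 cis to the C3 side chain. Steps 13 and 14 do not touch any stereocentre, and the final SMILES of 18 is identical to the target.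

## Compound list
1 | 4,4-dimethylcyclohexane-1,3-dione | O=C1CCC(C)(C)C(=O)C1 | starting material
2 | 2,4,4-trimethylcyclohexane-1,3-dione | O=C1CCC(C)(C)C(=O)C1C | intermediate
3 | 3-isobutoxy-2,6,6-trimethylcyclohex-2-en-1-one | CC(C)COC1=C(C)C(=O)C(C)(C)CC1 | intermediate
4 | 2-(1,3-dioxolan-2-yl)ethylmagnesium bromide | Br[Mg]CCC1OCCO1 | starting material
5 | 3-(2,6,6-trimethyl-3-oxocyclohex-1-en-1-yl)propanal | O=CCCC1=C(C)C(=O)CCC1(C)C | intermediate
6 | 3-butenylmagnesium bromide | C=CCC[Mg]Br | starting material
7 | 3-(3-hydroxyhept-6-en-1-yl)-2,4,4-trimethylcyclohex-2-en-1-one (racemic) | C=CCCC(O)CCC1=C(C)C(=O)CCC1(C)C | intermediate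
8 | 3-(3-oxohept-6-en-1-yl)-2,4,4-trimethylcyclohex-2-en-1-one | C=CCCC(=O)CCC1=C(C)C(=O)CCC1(C)C | intermediate
9 | 3-(3,3-dimethoxyhept-6-en-1-yl)-2,4,4-trimethylcyclohex-2-en-1-one | C=CCCC(OC)(OC)CCC1=C(C)C(=O)CCC1(C)C | intermediate
10 | 4,4-dimethoxy-6-(2,6,6-trimethyl-3-oxocyclohex-1-en-1-yl)hexanal | O=CCCC(OC)(OC)CCC1=C(C)C(=O)CCC1(C)C | intermediate
11 | (E)-crotyl-diisopinocampheylborane (from (−)-Ipc2BOMe; Ipc stereochemistry not drawn) | C/C=C/CB(C1C(C)C2CC(C1)C2(C)C)C1C(C)C2CC(C1)C2(C)C | starting material (reagent made in situ)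
12 | (3S,4R)-7,7-dimethoxy-3-methyl-9-(2,6,6-trimethyl-3-oxocyclohex-1-en-1-yl)non-1-en-4-ol | C=C[C@H](C)[C@H](O)CCC(OC)(OC)CCC1=C(C)C(=O)CCC1(C)C | intermediate
13 | O-mesylate of 12 | C=C[C@H](C)[C@H](OS(C)(=O)=O)CCC(OC)(OC)CCC1=C(C)C(=O)CCC1(C)C | intermediate
14 | (3S,4S)-4-hydroperoxy-7,7-dimethoxy-3-methyl-9-(2,6,6-trimethyl-3-oxocyclohex-1-en-1-yl)non-1-ene | C=C[C@H](C)[C@@H](OO)CCC(OC)(OC)CCC1=C(C)C(=O)CCC1(C)C | intermediate
15 | 3-methoxy-1,2-dioxane (C6 epimeric mixture) | C=C[C@H](C)[C@@H]1CCC(OC)(CCC2=C(C)C(=O)CCC2(C)C)OO1 | intermediate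
16 | vinyl-dioxane (3S,6R) | C=C[C@H](C)[C@@H]1CC[C@@](C)(CCC2=C(C)C(=O)CCC2(C)C)OO1 | intermediate
17 | carboxylic acid corresponding to the target | OC(=O)[C@H](C)[C@@H]1CC[C@@](C)(CCC2=C(C)C(=O)CCC2(C)C)OO1 | intermediate
18 | methyl diacarnoate A | COC(=O)[C@H](C)[C@@H]1CC[C@@](C)(CCC2=C(C)C(=O)CCC2(C)C)OO1 | target

## Summary
Total steps: 14. Longest linear sequence: 14.

Three steps most likely to fail:
1. **Step 12 (proposed new step).** AlMe3 may attack the O–O bond or the enone carbonyl, or the peroxycarbenium ion may fragment.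
   Fallback (known chemistry): From mesylate 13, unmask the ketone (PPTS, acetone/H2O) and do a chemoselective Petasis methylenation (Cp2TiMe2) of the aliphatic ketone. Then displace the mesylate with HOO⁻ as in step 10 and close the ring by acid-catalysed Markovnikov 6-exo hydroperoxide cyclization onto the 1,1-disubstituted alkene (cat. TfOH or Co(II)/silane). Separate the C6 epimers and continue with steps 13–14.
2. **Step 10.** The β-branched secondary mesylate may undergo E2 elimination instead of SN2.
   Fallback: Convert ketal 13 to the α-methoxy hydroperoxide (H2O2, CSA), then close the ring by intramolecular 6-exo-tet O-alkylation of the mesylate (Cs2CO3, DMF). This gives 15 directly, with inversion at C4.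
3. **Step 3.** Grignard addition to the hindered vinylogous-ester carbonyl next to CMe2 may be sluggish.
   Fallback: Start from 4,4-dimethylcyclohex-2-enone. Do a Cu-catalysed 1,4-addition of Grignard 4 (CuBr·SMe2, TMSCl), trap the enolate with MeI, dehydrogenate to the tetrasubstituted enone (Saegusa or IBX), then hydrolyze the dioxolane to give aldehyde 5.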